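**Retrosynthetic overview**
1. The enal comes from allylic oxidation (CH3 to CHO) of a 2-isopropenyl group, itself from dehydration of a 2-(2-hydroxyprop-2-yl) group; the tiglate comes from acylation of the (R)-benzylic alcohol after desilylation.
2. The C3 acetate comes from Baeyer–Villiger oxygen insertion into the C3–C(=O)CH3 bond of a trans-3-acetyl-2,3-dihydrobenzofuran. The plan rests on C3 of the dihydrofuran ring B (O1–C2–C3–C3a–C7a): as the acetyl compound it is benzylic and enolisable, so its trans relation to the C2 side chain is set by equilibration and then passed to oxygen with retention.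
3. The 3-acetyl group comes from a Weinreb amide, and that from the trans methyl ester, obtained by C3 epimerisation of the product of a dirhodium-carbenoid C–H insertion that forms C2–C3 and sets C2.
4. The diazo ester comes from a methyl arylacetate carrying the OCH2C(CH3)2OSiEt3 ether and the (R)-CH(OTBS)CH3 group, built from methyl 2-(2-hydroxyphenyl)acetate, acetyl chloride and isobutylene oxide; a CBS reduction sets the carbinol.
5. Ring order: benzene ring A is present in the starting material; ring B is the only ring formed (C–H insertion); the key step closes no ring.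

Key step: step 10

Abbreviations: TBS = tert-butyldimethylsilyl, TES = triethylsilyl, p-ABSA = 4-acetamidobenzenesulfonyl azide.

Assumption: the sense of induction at C2 in the carbenoid C–H insertion (step 7) is taken to be the one drawn; if a first run shows the opposite sense, the mirror-image catalyst is used and nothing else changes. In its fallback, whichever matched pair of auxiliary and catalyst delivers the drawn configuration is taken, as judged from a first run.

**Step 1**
Reactants: 1 methyl 2-(2-hydroxyphenyl)acetate; 2 acetyl chloride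
Product: 3 methyl 2-(5-acetyl-2-hydroxyphenyl)acetate
Conditions: AcCl (1.5 equiv), neat TfOH, 0 °C to rt; poured into MeOH, 0 °C to rt
Reagents that add atoms: none
Why: Friedel–Crafts acylation of a phenol in neat triflic acid, in which the hydroxyl group directs the acylium ion to its free para position C5, and the methanol quench keeps the side chain as the methyl ester.

**Step 2**
Reactants: 3 methyl 2-(5-acetyl-2-hydroxyphenyl)acetate; 4 2,2-dimethyloxirane (isobutylene oxide)
Product: 5 methyl 2-[5-acetyl-2-(2-hydroxy-2-methylpropoxy)phenyl]acetate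
Conditions: isobutylene oxide (3 equiv), K2CO3 (0.5 equiv), DMF, 90 °C, sealed tube
Reagents that add atoms: none
Why: Williamson-type etherification by base-catalysed SN2 opening of the epoxide at its unhindered CH2 terminus by the phenoxide, which gives the tertiary alcohol and leaves the ester and ketone untouched.

**Step 3**
Reactants: 5 methyl 2-[5-acetyl-2-(2-hydroxy-2-methylpropoxy)phenyl]acetate
Product: 6 methyl 2-[2-(2-hydroxy-2-methylpropoxy)-5-[(1R)-1-hydroxyethyl]phenyl]acetate
Conditions: (S)-2-methyl-CBS-oxazaborolidine (10 mol %), BH3·SMe2 (1.6 equiv), THF, −20 °C; MeOH quench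
Reagents that add atoms: none
Why: Corey–Bakshi–Shibata reduction, in which the (S)-oxazaborolidine–borane complex delivers hydride to the face of the aryl methyl ketone that gives the (R)-carbinol (as for acetophenone), while the methyl ester is not reduced at this temperature and the tertiary alcohol only consumes some borane.

**Step 4**
Reactants: 6 methyl 2-[2-(2-hydroxy-2-methylpropoxy)-5-[(1R)-1-hydroxyethyl]phenyl]acetate
Product: 7 methyl 2-[5-[(1R)-1-(tert-butyldimethylsilyloxy)ethyl]-2-(2-hydroxy-2-methylpropoxy)phenyl]acetate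
Conditions: TBSCl, imidazole, DMF, 0 °C to rt
Reagents that add atoms: tert-butyldimethylsilyl chloride, CC(C)(C)[Si](C)(C)Cl
Why: Silyl ether formation with a silyl chloride and imidazole, which is selective for the secondary benzylic alcohol because the tertiary alcohol does not react under these conditions.

**Step 5**
Reactants: 7 methyl 2-[5-[(1R)-1-(tert-butyldimethylsilyloxy)ethyl]-2-(2-hydroxy-2-methylpropoxy)phenyl]acetate
Product: 8 methyl 2-[5-[(1R)-1-(tert-butyldimethylsilyloxy)ethyl]-2-[2-methyl-2-(triethylsilyloxy)propoxy]phenyl]acetate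
Conditions: TESOTf, 2,6-lutidine, CH2Cl2, −78 to 0 °C
Reagents that add atoms: triethylsilyl trifluoromethanesulfonate, CC[Si](CC)(CC)OS(=O)(=O)C(F)(F)F
Why: Silylation of a tertiary alcohol with a silyl triflate and a hindered pyridine base, which removes the last free hydroxyl group that would otherwise undergo O–H insertion with the carbenoid.

**Step 6**
Reactants: 8 methyl 2-[5-[(1R)-1-(tert-butyldimethylsilyloxy)ethyl]-2-[2-methyl-2-(triethylsilyloxy)propoxy]phenyl]acetate
Product: 9 methyl 2-diazo-2-[5-[(1R)-1-(tert-butyldimethylsilyloxy)ethyl]-2-[2-methyl-2-(triethylsilyloxy)propoxy]phenyl]acetate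
Conditions: p-ABSA, DBU, MeCN, 0 °C to rt
Reagents that add atoms: 4-acetamidobenzenesulfonyl azide, CC(=O)Nc1ccc(cc1)S(=O)(=O)N=[N+]=[N-]
Why: Regitz diazo transfer, in which DBU deprotonates the arylacetate CH2 and the enolate takes N2 from the sulfonyl azide to give the donor/acceptor diazo ester.

**Step 7**
Reactants: 9 methyl 2-diazo-2-[5-[(1R)-1-(tert-butyldimethylsilyloxy)ethyl]-2-[2-methyl-2-(triethylsilyloxy)propoxy]phenyl]acetate
Product: 11 methyl (2R,3R)-5-[(1R)-1-(tert-butyldimethylsilyloxy)ethyl]-2-[2-(triethylsilyloxy)propan-2-yl]-2,3-dihydrobenzofuran-3-carboxylate (2,3-trans), via cis ester 10 (not isolated)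
Conditions: Rh2(S-PTTL)4 [dirhodium tetrakis(N-phthaloyl-(S)-tert-leucinate)] (1 mol %), toluene, −60 °C, slow addition of 9; then NaOMe (0.5 equiv), MeOH/THF, rt
Reagents that add atoms: none
Why: Intramolecular 1,5 C–H insertion of the rhodium donor/acceptor carbenoid into the ether CH2 forms the C2–C3 bond and closes ring B, the chiral carboxylate ligands choosing between the two diastereotopic hydrogens and so setting C2, and methoxide then epimerises C3 through the ester enolate to place the ester anti to the bulky C2 group, ring opening by loss of phenoxide being the stereoelectronically slow reverse of a 5-endo-trig closure.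

**Step 8**
Reactants: 11 methyl (2R,3R)-5-[(1R)-1-(tert-butyldimethylsilyloxy)ethyl]-2-[2-(triethylsilyloxy)propan-2-yl]-2,3-dihydrobenzofuran-3-carboxylate
Product: 12 (2R,3R)-5-[(1R)-1-(tert-butyldimethylsilyloxy)ethyl]-N-methoxy-N-methyl-2-[2-(triethylsilyloxy)propan-2-yl]-2,3-dihydrobenzofuran-3-carboxamide
Conditions: Me(MeO)NH·HCl, AlMe3, CH2Cl2, 0 °C to rt
Reagents that add atoms: N,O-dimethylhydroxylamine hydrochloride, CNOC.Cl
Why: Weinreb aminolysis, in which the aluminium amide made from AlMe3 and the amine salt converts the methyl ester into the N-methoxy-N-methylamide under non-basic conditions, so that C3 stays trans.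

**Step 9**
Reactants: 12 (2R,3R)-5-[(1R)-1-(tert-butyldimethylsilyloxy)ethyl]-N-methoxy-N-methyl-2-[2-(triethylsilyloxy)propan-2-yl]-2,3-dihydrobenzofuran-3-carboxamide
Product: 13 1-[(2R,3R)-5-[(1R)-1-(tert-butyldimethylsilyloxy)ethyl]-2-[2-(triethylsilyloxy)propan-2-yl]-2,3-dihydrobenzofuran-3-yl]ethanone (2,3-trans)
Conditions: MeMgBr, THF, −20 to 0 °C; aq NH4Cl; then DBU (0.1 equiv), CH2Cl2, rt
Reagents that add atoms: methylmagnesium bromide, C[Mg]Br
Why: Weinreb ketone synthesis, in which the Grignard reagent adds once to give a magnesium chelate that collapses to the methyl ketone only on work-up, and catalytic DBU then equilibrates C3 through the enolate so that the acetyl group sits trans to the C2 substituent under thermodynamic control.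

**Step 10**
Reactants: 13 1-[(2R,3R)-5-[(1R)-1-(tert-butyldimethylsilyloxy)ethyl]-2-[2-(triethylsilyloxy)propan-2-yl]-2,3-dihydrobenzofuran-3-yl]ethanone
Product: 14 (2R,3R)-5-[(1R)-1-(tert-butyldimethylsilyloxy)ethyl]-2-[2-(triethylsilyloxy)propan-2-yl]-2,3-dihydrobenzofuran-3-yl acetate (2,3-trans)
Conditions: mCPBA (2.5 equiv), NaHCO3, CH2Cl2, 0 °C to rt
Reagents that add atoms: 3-chloroperbenzoic acid, OOC(=O)c1cccc(Cl)c1
Why: Baeyer–Villiger oxidation: the peracid adds to the acetyl carbonyl to give the Criegee adduct, and C3 migrates from carbon to the peroxide oxygen as 3-chlorobenzoate leaves, so that oxygen enters the C3–C(acetyl) bond and the C3–O bond and the acetate ester are made in one event. The closest known reaction type is the peracid oxidation of methyl sec-alkyl and methyl 1-arylalkyl ketones to the corresponding acetates, which goes with retention at the migrating carbon. No ring is closed. No stereocentre is created: the C3 configuration fixed thermodynamically in 13 (acetyl anti to the silyloxyisopropyl group on C2) is carried over with retention, so C3 of the acetate follows in relative and absolute sense from the catalyst-set C2. The step needs migration of C3 in preference to the methyl group, which the secondary, benzylic character of C3 secures, and it needs the peracid to find no other oxidisable site, which is why the C2 side chain is still saturated and the C5 carbinol is reduced and silylated. The bicarbonate buffer keeps the silyl ethers and no C3 cation is formed, so loss of the C2 hydrogen with aromatisation to the benzofuran has no pathway.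

**Step 11**
Reactants: 14 (2R,3R)-5-[(1R)-1-(tert-butyldimethylsilyloxy)ethyl]-2-[2-(triethylsilyloxy)propan-2-yl]-2,3-dihydrobenzofuran-3-yl acetate
Product: 15 (2R,3R)-5-[(1R)-1-hydroxyethyl]-2-(2-hydroxypropan-2-yl)-2,3-dihydrobenzofuran-3-yl acetate
Conditions: HF·pyridine, pyridine, THF, 0 °C to rt
Reagents that add atoms: none
Why: Fluoride-mediated cleavage of both silyl ethers under buffered, weakly acidic conditions, which leave the C3 acetate and the two benzylic C–O bonds intact.

**Step 12**
Reactants: 15 (2R,3R)-5-[(1R)-1-hydroxyethyl]-2-(2-hydroxypropan-2-yl)-2,3-dihydrobenzofuran-3-yl acetate; 16 tiglic acid [(E)-2-methylbut-2-enoic acid]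
Product: 17 (1R)-1-[(2R,3R)-3-acetoxy-2-(2-hydroxypropan-2-yl)-2,3-dihydrobenzofuran-5-yl]ethyl (E)-2-methylbut-2-enoate
Conditions: DCC, DMAP (cat.), CH2Cl2, 0 °C to rt
Reagents that add atoms: none
Why: Steglich esterification, in which the carbodiimide-activated acid acylates the secondary benzylic alcohol without breaking its C–O bond (configuration retained), while the tertiary alcohol is too hindered to react.

**Step 13**
Reactants: 17 (1R)-1-[(2R,3R)-3-acetoxy-2-(2-hydroxypropan-2-yl)-2,3-dihydrobenzofuran-5-yl]ethyl (E)-2-methylbut-2-enoate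
Product: 18 (1R)-1-[(2S,3R)-3-acetoxy-2-(prop-1-en-2-yl)-2,3-dihydrobenzofuran-5-yl]ethyl (E)-2-methylbut-2-enoate
Conditions: Burgess reagent (methyl N-(triethylammoniosulfonyl)carbamate), toluene, 50 °C
Reagents that add atoms: none
Why: Burgess dehydration, in which the tertiary alcohol forms a sulfamate ester that undergoes thermal syn elimination, preferably with one of the six methyl hydrogens and not the single hindered C2–H, to give the isopropenyl group, a dehydration known for 2-(2-hydroxyprop-2-yl)-2,3-dihydrobenzofurans.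

**Step 14**
Reactants: 18 (1R)-1-[(2S,3R)-3-acetoxy-2-(prop-1-en-2-yl)-2,3-dihydrobenzofuran-5-yl]ethyl (E)-2-methylbut-2-enoate
Product: 20 (1R)-1-[(2S,3R)-3-acetoxy-2-(3-oxoprop-1-en-2-yl)-2,3-dihydrobenzofuran-5-yl]ethyl (E)-2-methylbut-2-enoate (target), via allylic alcohol 19 (not isolated)
Conditions: SeO2 (0.5 equiv), t-BuOOH (in decane), CH2Cl2, rt; then MnO2, CH2Cl2, rt
Reagents that add atoms: selenium dioxide, O=[Se]=O; tert-butyl hydroperoxide, CC(C)(C)OO
Why: Riley allylic oxidation with catalytic SeO2 and a hydroperoxide as terminal oxidant, in which an ene reaction at the isopropenyl methyl group and a [2,3]-sigmatropic shift give the allylic alcohol (CH3 is preferred to the tertiary C2–H and the electron-poor tiglate does not react), and MnO2 then oxidises the allylic alcohol to the enal.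

**Compound list**
1 | methyl 2-(2-hydroxyphenyl)acetate | COC(=O)Cc1ccccc1O | starting material
2 | acetyl chloride | CC(Cl)=O | starting material
3 | methyl 2-(5-acetyl-2-hydroxyphenyl)acetate | COC(=O)Cc1cc(C(C)=O)ccc1O | intermediate
4 | 2,2-dimethyloxirane (isobutylene oxide) | CC1(C)CO1 | starting material
5 | methyl 2-[5-acetyl-2-(2-hydroxy-2-methylpropoxy)phenyl]acetate | COC(=O)Cc1cc(C(C)=O)ccc1OCC(C)(C)O | intermediate
6 | methyl 2-[2-(2-hydroxy-2-methylpropoxy)-5-[(1R)-1-hydroxyethyl]phenyl]acetate | COC(=O)Cc1cc([C@@H](C)O)ccc1OCC(C)(C)O | intermediate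
7 | methyl 2-[5-[(1R)-1-(tert-butyldimethylsilyloxy)ethyl]-2-(2-hydroxy-2-methylpropoxy)phenyl]acetate | COC(=O)Cc1cc([C@@H](C)O[Si](C)(C)C(C)(C)C)ccc1OCC(C)(C)O | intermediate
8 | methyl 2-[5-[(1R)-1-(tert-butyldimethylsilyloxy)ethyl]-2-[2-methyl-2-(triethylsilyloxy)propoxy]phenyl]acetate | COC(=O)Cc1cc([C@@H](C)O[Si](C)(C)C(C)(C)C)ccc1OCC(C)(C)O[Si](CC)(CC)CC | intermediate
9 | methyl 2-diazo-2-[5-[(1R)-1-(tert-butyldimethylsilyloxy)ethyl]-2-[2-methyl-2-(triethylsilyloxy)propoxy]phenyl]acetate | COC(=O)C(=[N+]=[N-])c1cc([C@@H](C)O[Si](C)(C)C(C)(C)C)ccc1OCC(C)(C)O[Si](CC)(CC)CC | intermediate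
10 | methyl (2R,3S)-5-[(1R)-1-(tert-butyldimethylsilyloxy)ethyl]-2-[2-(triethylsilyloxy)propan-2-yl]-2,3-dihydrobenzofuran-3-carboxylate (2,3-cis, not isolated) | CC(C)(O[Si](CC)(CC)CC)[C@@H]1Oc2ccc([C@@H](C)O[Si](C)(C)C(C)(C)C)cc2[C@@H]1C(=O)OC | intermediate
11 | methyl (2R,3R)-5-[(1R)-1-(tert-butyldimethylsilyloxy)ethyl]-2-[2-(triethylsilyloxy)propan-2-yl]-2,3-dihydrobenzofuran-3-carboxylate (2,3-trans) | CC(C)(O[Si](CC)(CC)CC)[C@@H]1Oc2ccc([C@@H](C)O[Si](C)(C)C(C)(C)C)cc2[C@H]1C(=O)OC | intermediate
12 | (2R,3R)-5-[(1R)-1-(tert-butyldimethylsilyloxy)ethyl]-N-methoxy-N-methyl-2-[2-(triethylsilyloxy)propan-2-yl]-2,3-dihydrobenzofuran-3-carboxamide | CC(C)(O[Si](CC)(CC)CC)[C@@H]1Oc2ccc([C@@H](C)O[Si](C)(C)C(C)(C)C)cc2[C@H]1C(=O)N(C)OC | intermediate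
13 | 1-[(2R,3R)-5-[(1R)-1-(tert-butyldimethylsilyloxy)ethyl]-2-[2-(triethylsilyloxy)propan-2-yl]-2,3-dihydrobenzofuran-3-yl]ethanone (2,3-trans) | CC(C)(O[Si](CC)(CC)CC)[C@@H]1Oc2ccc([C@@H](C)O[Si](C)(C)C(C)(C)C)cc2[C@H]1C(C)=O | intermediate
14 | (2R,3R)-5-[(1R)-1-(tert-butyldimethylsilyloxy)ethyl]-2-[2-(triethylsilyloxy)propan-2-yl]-2,3-dihydrobenzofuran-3-yl acetate (2,3-trans) | CC(C)(O[Si](CC)(CC)CC)[C@@H]1Oc2ccc([C@@H](C)O[Si](C)(C)C(C)(C)C)cc2[C@H]1OC(C)=O | intermediate
15 | (2R,3R)-5-[(1R)-1-hydroxyethyl]-2-(2-hydroxypropan-2-yl)-2,3-dihydrobenzofuran-3-yl acetate | CC(C)(O)[C@@H]1Oc2ccc([C@@H](C)O)cc2[C@H]1OC(C)=O | intermediate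
16 | tiglic acid, (E)-2-methylbut-2-enoic acid | C/C=C(\C)C(=O)O | starting material
17 | (1R)-1-[(2R,3R)-3-acetoxy-2-(2-hydroxypropan-2-yl)-2,3-dihydrobenzofuran-5-yl]ethyl (E)-2-methylbut-2-enoate | CC(C)(O)[C@@H]1Oc2ccc([C@@H](C)OC(=O)/C(C)=C/C)cc2[C@H]1OC(C)=O | intermediate
18 | (1R)-1-[(2S,3R)-3-acetoxy-2-(prop-1-en-2-yl)-2,3-dihydrobenzofuran-5-yl]ethyl (E)-2-methylbut-2-enoate | C=C(C)[C@@H]1Oc2ccc([C@@H](C)OC(=O)/C(C)=C/C)cc2[C@H]1OC(C)=O | intermediate
19 | (1R)-1-[(2S,3R)-3-acetoxy-2-(3-hydroxyprop-1-en-2-yl)-2,3-dihydrobenzofuran-5-yl]ethyl (E)-2-methylbut-2-enoate (not isolated) | C=C(CO)[C@@H]1Oc2ccc([C@@H](C)OC(=O)/C(C)=C/C)cc2[C@H]1OC(C)=O | intermediate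
20 | (1R)-1-[(2S,3R)-3-acetoxy-2-(3-oxoprop-1-en-2-yl)-2,3-dihydrobenzofuran-5-yl]ethyl (E)-2-methylbut-2-enoate | C=C(C=O)[C@@H]1Oc2ccc([C@@H](C)OC(=O)/C(C)=C/C)cc2[C@H]1OC(C)=O | target

**Totals**
Total step count: 14. Longest linear sequence: 14 steps (from 1 to 20).

**Steps most likely to fail**

Step 7. The insertion has to take place at a hindered, neopentyl-type methylene, so discrimination between its two diastereotopic hydrogens may be poor and carbene dimerisation or attack on the silyl ether oxygen may compete. The (R)-carbinol makes the two C2 epimers diastereomers, so the outcome can be read on the crude product. The fallback moves stereocontrol from the catalyst alone to a covalently bound auxiliary, a known variant of the same ring synthesis. It sets out from 8: LiOH in THF/H2O should give the arylacetic acid F1, and DCC/DMAP esterification with 2-hydroxy-1-(pyrrolidin-1-yl)propan-1-one (the enantiomer that gives the 2R,3R ring in the insertion) the lactamide ester F2. Diazo transfer (p-ABSA, DBU) should give the diazo lactamide ester F3. The matched enantiomer of Rh2(DOSP)4 [dirhodium tetrakis(N-(4-dodecylbenzenesulfonyl)prolinate)] in CH2Cl2 should then insert under double stereodifferentiation to give the trans dihydrobenzofuran lactamide ester F4. NaOMe in MeOH transesterifies F4, releases the auxiliary and returns to the route at 11.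

Step 13. The syn elimination may go in part toward the C2–H, which would give an exocyclic enol ether that loses acetic acid and aromatises, and the benzylic tiglate has to tolerate the heating. The fallback changes the order of the end game, so that the alkene is made by a base-mediated E2 elimination before the tiglate is in place. It sets out from 14: a short treatment with HF·pyridine/pyridine at 0 °C should cleave the tertiary triethylsilyl ether well before the secondary TBS ether and give the tertiary alcohol F5. SOCl2/pyridine at −20 °C (chlorosulfite, loss of a methyl proton) should give the isopropenyl silyl ether F6. TBAF buffered with AcOH should free the benzylic alcohol F7, and DCC/DMAP esterification with 16 returns to the route at 18.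

Step 14. The selenium ene reaction may lose site selectivity (attack at the C2–H or at the tiglate methyl groups), may over-oxidise, or the acidic selenium species may promote loss of the acetate. The fallback brings the oxygen in by substitution in place of a selenium ene reaction. It sets out from 18: ene-type chlorination with hypochlorous acid (Ca(OCl)2, solid CO2, CH2Cl2/H2O, 0 °C) should shift the double bond and give the allylic chloride F8. Ganem oxidation (Kornblum-type displacement and elimination) with trimethylamine N-oxide in DMSO at rt should then give the enal and return to the route at 20.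

**Further compounds**
F1 | step 7 | 2-[5-[(1R)-1-(tert-butyldimethylsilyloxy)ethyl]-2-[2-methyl-2-(triethylsilyloxy)propoxy]phenyl]acetic acid | OC(=O)Cc1cc([C@@H](C)O[Si](C)(C)C(C)(C)C)ccc1OCC(C)(C)O[Si](CC)(CC)CC
F2 | step 7 | 1-oxo-1-(pyrrolidin-1-yl)propan-2-yl 2-[5-[(1R)-1-(tert-butyldimethylsilyloxy)ethyl]-2-[2-methyl-2-(triethylsilyloxy)propoxy]phenyl]acetate (the auxiliary, a single enantiomer, is drawn without its configuration in F2–F4) | CC(OC(=O)Cc1cc([C@@H](C)O[Si](C)(C)C(C)(C)C)ccc1OCC(C)(C)O[Si](CC)(CC)CC)C(=O)N1CCCC1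
F3 | step 7 | 1-oxo-1-(pyrrolidin-1-yl)propan-2-yl 2-diazo-2-[5-[(1R)-1-(tert-butyldimethylsilyloxy)ethyl]-2-[2-methyl-2-(triethylsilyloxy)propoxy]phenyl]acetate | CC(OC(=O)C(=[N+]=[N-])c1cc([C@@H](C)O[Si](C)(C)C(C)(C)C)ccc1OCC(C)(C)O[Si](CC)(CC)CC)C(=O)N1CCCC1
F4 | step 7 | 1-oxo-1-(pyrrolidin-1-yl)propan-2-yl (2R,3R)-5-[(1R)-1-(tert-butyldimethylsilyloxy)ethyl]-2-[2-(triethylsilyloxy)propan-2-yl]-2,3-dihydrobenzofuran-3-carboxylate | CC(C)(O[Si](CC)(CC)CC)[C@@H]1Oc2ccc([C@@H](C)O[Si](C)(C)C(C)(C)C)cc2[C@H]1C(=O)OC(C)C(=O)N1CCCC1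
F5 | step 13 | (2R,3R)-5-[(1R)-1-(tert-butyldimethylsilyloxy)ethyl]-2-(2-hydroxypropan-2-yl)-2,3-dihydrobenzofuran-3-yl acetate | CC(C)(O)[C@@H]1Oc2ccc([C@@H](C)O[Si](C)(C)C(C)(C)C)cc2[C@H]1OC(C)=O
F6 | step 13 | (2S,3R)-5-[(1R)-1-(tert-butyldimethylsilyloxy)ethyl]-2-(prop-1-en-2-yl)-2,3-dihydrobenzofuran-3-yl acetate | C=C(C)[C@@H]1Oc2ccc([C@@H](C)O[Si](C)(C)C(C)(C)C)cc2[C@H]1OC(C)=O
F7 | step 13 | (2S,3R)-5-[(1R)-1-hydroxyethyl]-2-(prop-1-en-2-yl)-2,3-dihydrobenzofuran-3-yl acetate | C=C(C)[C@@H]1Oc2ccc([C@@H](C)O)cc2[C@H]1OC(C)=O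
F8 | step 14 | (1R)-1-[(2S,3R)-3-acetoxy-2-(3-chloroprop-1-en-2-yl)-2,3-dihydrobenzofuran-5-yl]ethyl (E)-2-methylbut-2-enoate | C=C(CCl)[C@@H]1Oc2ccc([C@@H](C)OC(=O)/C(C)=C/C)cc2[C@H]1OC(C)=O
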